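The pitfall with these flasks was to compare their charges, which are equal, when what differs is the hour at which each charge goes to work.

| flask | substrate | partner | remark | time |
|---|---|---|---|---|
| birch | 0.10 M | 0.10 M | run made earlier |  |
| cedar | 0.10 M | 0.050 M | run made earlier |  |
| alder | 0.10 M | 0.20 M | run made earlier |  |
| east | 0.10 M | 0.100 M (fed, over 8.0 h) | all else is in the flask from the start; the feed brings no volume worth counting | 20 h |
| south-west | 0.10 M (fed, over 8.0 h) | 0.100 M | all else is in the flask from the start; the feed brings no volume worth counting | 20 h |
| south-east | 0.10 M | 0.100 M | everything together at the start | 20 h |

| run | time / h | target / % |
|---|---|---|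
| birch | 5.00 | 22.5 |
| birch | 10.0 | 41.2 |
| birch | 15.0 | 51.1 |
| birch | 20.0 | 57.8 |
| cedar | 6.00 | 17.9 |
| cedar | 12.0 | 29.4 |
| cedar | 20.0 | 37.1 |
| cedar | 25.0 | 38.5 |
| alder | 3.00 | 19.1 |
| alder | 8.00 | 50.0 |
| alder | 15.0 | 72.7 |
| alder | 25.0 | 84.1 |

(scatter of a reading: 1 percentage point)

- for target the crystals are counted in
- as a solid, counted per litre of solution: crystals
- the numbers in the tables scatter by 1 percentage point (one standard deviation)
- what may be going on: substrate <-> open intermediate; partner -> second intermediate; open intermediate + second intermediate -> target; 2 second intermediate -> homo product; crystals <-> target; partner -> decomposition product

- which flask leads in amount of target, in percent of the substrate charged ("all alike" within 1.5 percentage points) (east / south-west / south-east / all alike)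
- how much target is there at the end, in percent of the substrate charged: east
- how much target is there at the end, in percent of the substrate charged: south-west
- how much target is there at the end, in percent of the substrate charged: south-east

On the card, partner passes into second intermediate, which then couples with open intermediate to give target or pairs to homo product. In the cedar run partner is the limiting reagent, so I read that curve as partner's own decay. I took the last reading, 38.5%, as the plateau, and the gaps below it gave a rate of 0.136 /h. From that came partner's clock, the time in which half of the partner present passes on, 5.09 h.

The feed of 8.0 h is longer than this clock. So by this clock 66.4% of the partner in south-west had passed on by the end of the substrate feed, and I expected part of it to pair. In east, partner arrives on average half a feed late, so I read that flask as the birch run at 16.0 h, interpolated to 52.4%. South-east repeats birch, 57.8%, and I put south-west below east. So I committed to south-east.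

The weak link was the plateau, since cedar still gained 1.4 percentage points at the end. Two slopes need no plateau: those between the first two readings and between the second and the last give 0.106 /h, a clock of 6.54 h. By the two clocks, the partner left in south-east at 20 h came to 6.57% and 12.0% of its charge. My figure for east used neither clock, so it stood.

The forecast named south-east: 58% (56% to 60%), east 53% (47% to 58%), south-west 46% (39% to 52%). It used a partner rate of 0.08 per hour where I had 0.136 /h and 0.106 /h, and it held that “Feeding substrate wastes early intermediate as homo product”.

The flasks gave south-east in the lead with 59.0%, east 56.5%, south-west 47.0%.

    substrate ⇌ open intermediate (K = 1.06, k = 0.358 /h)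
    partner → second intermediate (k = 0.116 /h)
    open intermediate + second intermediate → target (k = 13.1 /M/h)
    2 second intermediate → homo product (k = 10.2 /M/h)
    crystals ⇌ target, rate k5*(cs5 - [target]) while solid is left; crystals form when [target] > cs5 (solubility = 37.0 mM, k = 3.76 /h)
    partner → decomposition product (k = 1.74 × 10⁻⁴ /h)

The largest single effect on the gap between south-east and south-west is the pairing to homo product: with that step taken away, the gap falls from 12 points to 0.75 points. The clock shows when it happens. For the end of the feed it gave 33.6% to 42.8% of partner left; south-west holds 39.5%, and by then that flask has made 77.6% of the homo product it holds at 20.0 h. A neighbour of south-east charged with 0.40 M of partner, for which the clock gives 6.57% to 12.0%, keeps 9.79% of its own charge of partner at 20.0 h.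

(The data come from a simulation with constants of no real substance, noise included.)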